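**Strategy.** Numbering: C1 is the quaternary carbinol, C7 its CH2O carbon, C2 and C5 the ring benzoate carbons, C3=C4 the alkene, C6 the secondary carbinol. Because C7–C1–C6 is a dihydroxyacetone unit and the tertiary carbinol C1 adjoins oxygenated C2, the cyclohexene ring is cut at C1–C2 as an acyloin. One carbene-catalysed crossed benzoin joins the enal carbon C2 to the ketone C1 of an acetonide-protected dioxanone, closing the carbocycle cis-fused to the dioxane ring and setting C1. The precursor is a Z-enal (C2–C4) with a silyl ether at C5, attached to C6, the α-carbon of 2,2-dimethyl-1,3-dioxan-5-one. It is assembled by an L-proline anti aldol that fixes C5 and C6.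

Key step: step 8

Remark on locants: in 1,3-benzodioxine numbering the quaternary carbinol C1 is C4a (it bears the C4 methylene, not the ring oxygen), C2 is C5, C5 is C8 and C6 is C8a. The key-step product is therefore a 4a-hydroxy-8-silyloxy-5-one.

Remark on precursor design: the C5 oxygen is kept as a silyl ether (TBS = tert-butyldimethylsilyl) through the key step. An ester there would be a leaving group vinylogous to the acyl-anion carbon. The C1-C2 carbinol stays unprotected until after reduction.

Step 1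
Reactants: 1 but-2-yne-1,4-diol
Product: 2 4-(tert-butyldimethylsilyloxy)but-2-yn-1-ol
Conditions: TBSCl (0.33 equiv), imidazole, THF/DMF, 0 °C → rt (diol in threefold excess)
Reagents that add atoms: tert-butyldimethylsilyl chloride, CC(C)(C)[Si](C)(C)Cl
Why: O-silylation of a symmetric diol used in excess should give mainly the mono-silyl ether, the surplus diol being removed by aqueous extraction.

Step 2
Reactants: 2 4-(tert-butyldimethylsilyloxy)but-2-yn-1-ol
Product: 3 4-(tert-butyldimethylsilyloxy)but-2-ynal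
Conditions: PhI(OAc)2 (1.1 equiv), TEMPO (10 mol%), CH2Cl2, rt
Reagents that add atoms: none
Why: Oxoammonium (TEMPO/hypervalent iodine) oxidation should take the primary propargylic alcohol to the ynal without over-oxidation and without touching the silyl ether.

Step 3
Reactants: 3 4-(tert-butyldimethylsilyloxy)but-2-ynal; 4 2,2-dimethyl-1,3-dioxan-5-one
Product: 6 (4S)-4-[(1S)-4-(tert-butyldimethylsilyloxy)-1-hydroxybut-2-yn-1-yl]-2,2-dimethyl-1,3-dioxan-5-one
Conditions: L-proline 5 (30 mol%), DMF, 4 °C
Reagents that add atoms: none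
Why: Proline enamine aldol, in which the ring-enforced E-enamine of 4 adds to the carboxylic-acid-activated, non-enolisable ynal through a chair-like hydrogen-bonded transition state, should give the anti adduct and so set C6 (S) and C5 (S) with the cis O/O relationship needed in the ring.

Step 4
Reactants: 6 (4S)-4-[(1S)-4-(tert-butyldimethylsilyloxy)-1-hydroxybut-2-yn-1-yl]-2,2-dimethyl-1,3-dioxan-5-one
Product: 7 (4S)-4-[(1S)-1,4-bis(tert-butyldimethylsilyloxy)but-2-yn-1-yl]-2,2-dimethyl-1,3-dioxan-5-one
Conditions: TBSOTf (1.1 equiv), 2,6-lutidine, CH2Cl2, −78 °C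
Reagents that add atoms: tert-butyldimethylsilyl trifluoromethanesulfonate, CC(C)(C)[Si](C)(C)OS(=O)(=O)C(F)(F)F
Why: O-silylation with a silyl triflate and a hindered base at low temperature should cap the β-hydroxy ketone before retro-aldol, dehydration or C6 epimerisation can intervene.

Step 5
Reactants: 7 (4S)-4-[(1S)-1,4-bis(tert-butyldimethylsilyloxy)but-2-yn-1-yl]-2,2-dimethyl-1,3-dioxan-5-one
Product: 8 (4S)-4-[(1S,2Z)-1,4-bis(tert-butyldimethylsilyloxy)but-2-en-1-yl]-2,2-dimethyl-1,3-dioxan-5-one
Conditions: H2 (1 atm), Pd on CaCO3 poisoned with Pb(OAc)2 (Lindlar-type), quinoline, EtOAc, rt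
Reagents that add atoms: none
Why: Lindlar semihydrogenation adds H2 syn across the alkyne to give the Z-alkene (C3=C4), while ketone, silyl ethers and acetonide are inert.

Step 6
Reactants: 8 (4S)-4-[(1S,2Z)-1,4-bis(tert-butyldimethylsilyloxy)but-2-en-1-yl]-2,2-dimethyl-1,3-dioxan-5-one
Product: 9 (4S)-4-[(1S,2Z)-1-(tert-butyldimethylsilyloxy)-4-hydroxybut-2-en-1-yl]-2,2-dimethyl-1,3-dioxan-5-one
Conditions: HF·pyridine, pyridine, THF, 0 °C
Reagents that add atoms: none
Why: Sterically differentiated desilylation with buffered HF·pyridine should cleave the unhindered primary allylic silyl ether well before the secondary one next to the ring, and the non-basic medium avoids silyl migration and leaves the acetonide intact.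

Step 7
Reactants: 9 (4S)-4-[(1S,2Z)-1-(tert-butyldimethylsilyloxy)-4-hydroxybut-2-en-1-yl]-2,2-dimethyl-1,3-dioxan-5-one
Product: 10 (4S)-4-[(1S,2Z)-1-(tert-butyldimethylsilyloxy)-4-oxobut-2-en-1-yl]-2,2-dimethyl-1,3-dioxan-5-one
Conditions: PhI(OAc)2 (1.1 equiv), TEMPO (10 mol%), CH2Cl2, 0 °C → rt; used directly
Reagents that add atoms: none
Why: Oxoammonium oxidation of a Z-allylic alcohol under base-free, nucleophile-free conditions should give the Z-enal without alkene isomerisation or C6 epimerisation.

Step 8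
Reactants: 10 (4S)-4-[(1S,2Z)-1-(tert-butyldimethylsilyloxy)-4-oxobut-2-en-1-yl]-2,2-dimethyl-1,3-dioxan-5-one
Product: 11 (4aR,8S,8aS)-8-(tert-butyldimethylsilyloxy)-4a-hydroxy-2,2-dimethyl-8,8a-dihydro-4H-1,3-benzodioxin-5(4aH)-one (cis-fused)
Conditions: 2-(pentafluorophenyl)-6,7-dihydro-5H-pyrrolo[2,1-c][1,2,4]triazol-2-ium tetrafluoroborate (20 mol%), iPr2NEt (20 mol%), toluene (0.02 M), rt
Reagents that add atoms: none
Why: The free carbene adds to the C2 aldehyde and proton transfer gives the Breslow intermediate, whose C2 carbon attacks the C1 ketone; collapse of the adduct releases the carbene and leaves the C2 ketone conjugated with C3=C4. The closest known reaction type is the triazolium-catalysed intramolecular crossed aldehyde–ketone benzoin, and the electron-poor N-pentafluorophenyl triazolium is chosen because it steers enals toward acyl-anion rather than homoenolate reactivity. The carbocycle closes 6-exo-trig onto the dioxanone carbonyl, which is activated by its two α-oxygens. C1 is set by the substrate: with the tether equatorial on C6, axial attack through a chair-like array that keeps the C5 silyl ether pseudoequatorial should give only the cis ring fusion, placing the new C1 hydroxyl trans to the C6 oxygen and C7 cis to it. The step needs benzoin chemistry to win over homoenolate and redox pathways and needs the Z-alkene to persist: the Z geometry keeps C4 out of reach of the ketone so no other ring can form, the C5 silyl ether is too poor a leaving group for vinylogous elimination, and a weak amine base in dilute aprotic solution disfavours β-protonation, C6 epimerisation, β-elimination and intermolecular benzoin.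

Step 9
Reactants: 11 (4aR,8S,8aS)-8-(tert-butyldimethylsilyloxy)-4a-hydroxy-2,2-dimethyl-8,8a-dihydro-4H-1,3-benzodioxin-5(4aH)-one
Product: 12 (4aS,5R,8S,8aS)-8-(tert-butyldimethylsilyloxy)-2,2-dimethyl-4a,5,8,8a-tetrahydro-4H-1,3-benzodioxine-4a,5-diol
Conditions: NaBH4, CeCl3·7H2O, MeOH, −78 °C
Reagents that add atoms: none
Why: Luche 1,2-reduction, in which hydride should reach C2 from the convex face of the cis-fused bicycle (the face of the C1 hydroxyl, away from the dioxane ring, its axial C6–O bond and the C5 silyl ether), sets C2 with its hydroxyl trans to C1–OH and cis to the C5 and C6 oxygens.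

Step 10
Reactants: 12 (4aS,5R,8S,8aS)-8-(tert-butyldimethylsilyloxy)-2,2-dimethyl-4a,5,8,8a-tetrahydro-4H-1,3-benzodioxine-4a,5-diol
Product: 13 (4aS,5R,8S,8aS)-2,2-dimethyl-4a,5,8,8a-tetrahydro-4H-1,3-benzodioxine-4a,5,8-triol
Conditions: Bu4NF, THF, 0 °C → rt
Reagents that add atoms: none
Why: Fluoride desilylation of the secondary allylic silyl ether is done before any ester is present, so nothing base-labile is exposed and no free hydroxyl sits next to C5 for silyl migration.

Step 11
Reactants: 13 (4aS,5R,8S,8aS)-2,2-dimethyl-4a,5,8,8a-tetrahydro-4H-1,3-benzodioxine-4a,5,8-triol; 14 benzoyl chloride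
Product: 15 (4aS,5R,8S,8aS)-4a-hydroxy-2,2-dimethyl-4a,5,8,8a-tetrahydro-4H-1,3-benzodioxine-5,8-diyl dibenzoate
Conditions: BzCl 14 (2.5 equiv), pyridine, DMAP (cat.), CH2Cl2, 0 °C → rt
Reagents that add atoms: benzoyl chloride 14, O=C(Cl)c1ccccc1
Why: DMAP-catalysed acylation should esterify both secondary allylic hydroxyls (C2 and C5) in one operation while the hindered tertiary C1 hydroxyl stays free.

Step 12
Reactants: 15 (4aS,5R,8S,8aS)-4a-hydroxy-2,2-dimethyl-4a,5,8,8a-tetrahydro-4H-1,3-benzodioxine-5,8-diyl dibenzoate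
Product: 16 (1R,2R,5S,6S)-1,6-dihydroxy-1-(hydroxymethyl)cyclohex-3-ene-2,5-diyl dibenzoate
Conditions: AcOH/H2O (4:1), 40 °C
Reagents that add atoms: none
Why: Mild aqueous-acid hydrolysis of the 1,3-dioxane acetonide should free the C6 and C7 hydroxyls under conditions in which benzoates neither hydrolyse nor migrate appreciably.

Step 13
Reactants: 16 (1R,2R,5S,6S)-1,6-dihydroxy-1-(hydroxymethyl)cyclohex-3-ene-2,5-diyl dibenzoate; 14 benzoyl chloride
Product: 17 [(1R,2R,5S,6S)-2,5-bis(benzoyloxy)-1,6-dihydroxycyclohex-3-en-1-yl]methyl benzoate (target)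
Conditions: BzCl 14 (1.05 equiv), pyridine, CH2Cl2, −30 → 0 °C
Reagents that add atoms: benzoyl chloride 14, O=C(Cl)c1ccccc1
Why: Kinetically selective acylation should take the primary C7 hydroxyl in preference to the secondary C6 hydroxyl (flanked by quaternary C1 and the C5 benzoate) and the tertiary C1 hydroxyl when a near-stoichiometric amount of acyl chloride is used cold.

**Compound list**

1 | but-2-yne-1,4-diol | OCC#CCO | starting material
2 | 4-(tert-butyldimethylsilyloxy)but-2-yn-1-ol | CC(C)(C)[Si](C)(C)OCC#CCO | intermediate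
3 | 4-(tert-butyldimethylsilyloxy)but-2-ynal | CC(C)(C)[Si](C)(C)OCC#CC=O | intermediate
4 | 2,2-dimethyl-1,3-dioxan-5-one | CC1(C)OCC(=O)CO1 | starting material
5 | L-proline, (S)-pyrrolidine-2-carboxylic acid (catalyst) | OC(=O)[C@@H]1CCCN1 | starting material
6 | (4S)-4-[(1S)-4-(tert-butyldimethylsilyloxy)-1-hydroxybut-2-yn-1-yl]-2,2-dimethyl-1,3-dioxan-5-one | CC(C)(C)[Si](C)(C)OCC#C[C@H](O)[C@@H]1OC(C)(C)OCC1=O | intermediate
7 | (4S)-4-[(1S)-1,4-bis(tert-butyldimethylsilyloxy)but-2-yn-1-yl]-2,2-dimethyl-1,3-dioxan-5-one | CC(C)(C)[Si](C)(C)OCC#C[C@H](O[Si](C)(C)C(C)(C)C)[C@@H]1OC(C)(C)OCC1=O | intermediate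
8 | (4S)-4-[(1S,2Z)-1,4-bis(tert-butyldimethylsilyloxy)but-2-en-1-yl]-2,2-dimethyl-1,3-dioxan-5-one | CC(C)(C)[Si](C)(C)OC/C=C\[C@H](O[Si](C)(C)C(C)(C)C)[C@@H]1OC(C)(C)OCC1=O | intermediate
9 | (4S)-4-[(1S,2Z)-1-(tert-butyldimethylsilyloxy)-4-hydroxybut-2-en-1-yl]-2,2-dimethyl-1,3-dioxan-5-one | OC/C=C\[C@H](O[Si](C)(C)C(C)(C)C)[C@@H]1OC(C)(C)OCC1=O | intermediate
10 | (4S)-4-[(1S,2Z)-1-(tert-butyldimethylsilyloxy)-4-oxobut-2-en-1-yl]-2,2-dimethyl-1,3-dioxan-5-one | O=C/C=C\[C@H](O[Si](C)(C)C(C)(C)C)[C@@H]1OC(C)(C)OCC1=O | intermediate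
11 | (4aR,8S,8aS)-8-(tert-butyldimethylsilyloxy)-4a-hydroxy-2,2-dimethyl-8,8a-dihydro-4H-1,3-benzodioxin-5(4aH)-one, cis-fused | O=C1C=C[C@H](O[Si](C)(C)C(C)(C)C)[C@@H]2OC(C)(C)OC[C@]12O | intermediate
12 | (4aS,5R,8S,8aS)-8-(tert-butyldimethylsilyloxy)-2,2-dimethyl-4a,5,8,8a-tetrahydro-4H-1,3-benzodioxine-4a,5-diol | O[C@@H]1C=C[C@H](O[Si](C)(C)C(C)(C)C)[C@@H]2OC(C)(C)OC[C@]12O | intermediate
13 | (4aS,5R,8S,8aS)-2,2-dimethyl-4a,5,8,8a-tetrahydro-4H-1,3-benzodioxine-4a,5,8-triol | O[C@@H]1C=C[C@H](O)[C@@H]2OC(C)(C)OC[C@]12O | intermediate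
14 | benzoyl chloride | O=C(Cl)c1ccccc1 | starting material
15 | (4aS,5R,8S,8aS)-4a-hydroxy-2,2-dimethyl-4a,5,8,8a-tetrahydro-4H-1,3-benzodioxine-5,8-diyl dibenzoate | O=C(O[C@@H]1C=C[C@H](OC(=O)c3ccccc3)[C@@H]2OC(C)(C)OC[C@]12O)c1ccccc1 | intermediate
16 | (1R,2R,5S,6S)-1,6-dihydroxy-1-(hydroxymethyl)cyclohex-3-ene-2,5-diyl dibenzoate | OC[C@]1(O)[C@H](OC(=O)c2ccccc2)C=C[C@H](OC(=O)c2ccccc2)[C@@H]1O | intermediate
17 | [(1R,2R,5S,6S)-2,5-bis(benzoyloxy)-1,6-dihydroxycyclohex-3-en-1-yl]methyl benzoate | O=C(OC[C@]1(O)[C@H](OC(=O)c2ccccc2)C=C[C@H](OC(=O)c2ccccc2)[C@@H]1O)c1ccccc1 | target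

**Totals.** 13 steps; longest linear sequence 13 steps (1 → 17), with 4, 5 and 14 brought in as purchased.

**Steps most likely to fail**

1. Step 8. The enal may leave the acyl-anion manifold (β-protonation and redox isomerisation through the homoenolate, or Z→E isomerisation that makes closure impossible). Addition to the ketone may also be too slow to compete, or the ring-fusion selectivity may erode through C6 epimerisation. The fallback sets out from 10 and forms the same C1–C2 bond reductively. SmI2 (2.5 equiv) with t-BuOH in THF at −78 °C should effect intramolecular ketyl–carbonyl (pinacol) coupling of the aldehyde and ketone carbonyls. The expected product is the cis-1,2-diol (4aS,5S,8S,8aS)-8-(tert-butyldimethylsilyloxy)-2,2-dimethyl-4a,5,8,8a-tetrahydro-4H-1,3-benzodioxine-4a,5-diol F1. Parikh–Doering oxidation (SO3·pyridine, DMSO, iPr2NEt) of its secondary allylic hydroxyl then returns the route at 11. Because C2 becomes a carbonyl again, its configuration in F1 does not matter.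

2. Step 3. The secondary amine may add in conjugate fashion to the ynal and be lost as catalyst, or the slim linear acceptor may give poor anti/syn and enantiofacial discrimination. The fallback sets out from 3 and 4. The dicyclohexylboron enolate of 4 (Cy2BCl, Et3N, Et2O, −78 °C) is added to 3. The ring-enforced E-enolate should react through a closed chair (Zimmerman–Traxler) transition state to give the racemic anti aldol, racemic (4S*)-4-[(1S*)-4-(tert-butyldimethylsilyloxy)-1-hydroxybut-2-yn-1-yl]-2,2-dimethyl-1,3-dioxan-5-one F2. Lipase kinetic resolution follows (immobilised Candida antarctica lipase B, vinyl acetate, tert-butyl methyl ether). By the usual empirical enantiopreference of lipases for secondary alcohols it should acetylate the (4R,1′R) enantiomer to (1R)-4-(tert-butyldimethylsilyloxy)-1-[(4R)-2,2-dimethyl-5-oxo-1,3-dioxan-4-yl]but-2-yn-1-yl acetate F3. The unreacted (4S,1′S) alcohol is 6, where the route is rejoined.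

3. Step 13. Acylation may spread to the C6 hydroxyl, or the C5 benzoate may migrate to the cis C6 oxygen in the basic medium, lowering regioselectivity. The fallback sets out from 16. Bu2SnO (toluene, reflux with removal of water) should tie the C1 and C7 oxygens into the stannylene acetal, the 2,2-dibutyl-1,3,2-dioxastannolane spiro-fused at C1 of 16 F4. In this acetal the primary oxygen is the activated nucleophile. BzCl at 0 °C should then acylate that oxygen only, and aqueous work-up gives 17.

**Further compounds**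

F1 | step 8 | (4aS,5S,8S,8aS)-8-(tert-butyldimethylsilyloxy)-2,2-dimethyl-4a,5,8,8a-tetrahydro-4H-1,3-benzodioxine-4a,5-diol | O[C@H]1C=C[C@H](O[Si](C)(C)C(C)(C)C)[C@@H]2OC(C)(C)OC[C@]12O
F2 | step 3 | racemic (4S*)-4-[(1S*)-4-(tert-butyldimethylsilyloxy)-1-hydroxybut-2-yn-1-yl]-2,2-dimethyl-1,3-dioxan-5-one | CC(C)(C)[Si](C)(C)OCC#C[C@H](O)[C@@H]1OC(C)(C)OCC1=O.CC(C)(C)[Si](C)(C)OCC#C[C@@H](O)[C@H]1OC(C)(C)OCC1=O
F3 | step 3 | (1R)-4-(tert-butyldimethylsilyloxy)-1-[(4R)-2,2-dimethyl-5-oxo-1,3-dioxan-4-yl]but-2-yn-1-yl acetate | CC(C)(C)[Si](C)(C)OCC#C[C@@H](OC(C)=O)[C@H]1OC(C)(C)OCC1=O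
F4 | step 13 | stannylene acetal of 16 (2,2-dibutyl-1,3,2-dioxastannolane across the C1 and C7 oxygens) | CCCC[Sn]2(CCCC)OC[C@]1(O2)[C@H](OC(=O)c3ccccc3)C=C[C@H](OC(=O)c3ccccc3)[C@@H]1O
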